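**Analysis of the target**

The target 18 is 2,5-dihydroxy-3-methyl-6-pentadecyl-1,4-benzoquinone, a single six-membered carbocycle in which every ring carbon is substituted. Numbering used throughout: C1 is the carbonyl carbon next to the pentadecyl-bearing carbon C6, C2 carries a hydroxyl, C3 the methyl, C4 is the second carbonyl and C5 carries the second hydroxyl. There is no stereocenter and no double-bond geometry to set, so the difficulty is purely regiochemical: four oxygens and two different alkyl groups on six contiguous carbons, with the alkyl groups para to each other. The 2,5-dihydroxyquinone is a double vinylogous acid, chelating and easily reduced, and its two tautomers (carbonyls at C1/C4 or at C2/C5) interconvert by proton shift, so the oxygens only have to reach the right carbons, not a particular carbonyl/hydroxyl order. The ring degrades in hot alkali when oxidants are present, which argues for forming the quinone late and freeing the dihydroxyquinone last. Substitution on a preformed quinone or arene would have to tell the methyl site from the pentadecyl site, which is unreliable. The strategy rests on C3 lying between two oxygenated carbons (C2 and C4) with C6 meta to both: without the C1 and C5 oxygens the ring is a 2-methyl-5-pentadecylresorcinol, in which C2–C3 is an oxygen-plus-methyl two-carbon unit and C4–C5–C6–C1 a four-carbon unit with the chain on C6.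

**Retrosynthetic reasoning**

The C2 hydroxyl of 18 is traced back to the C2 ethoxy group of 2-ethoxy-5-hydroxy-3-methyl-6-pentadecyl-1,4-benzoquinone 17 (C2–O bond). In 17 the ethoxy group is the alkoxy end of a vinylogous ester (O–C2=C3–C4=O), so aqueous base can exchange it for hydroxyl by addition–elimination. This comes last because the free dihydroxyquinone is the most polar and most fragile compound of the series, and because the ethyl group, which arrives with the key step, keeps one oxygen masked while the other two are introduced.

17 is traced back to 2-ethoxy-3-methyl-6-pentadecyl-1,4-benzoquinone 14 by removing the C5 oxygen. C5 is the only ring carbon of 14 that bears hydrogen and it is the β-carbon of the C1 enone, so an oxygen nucleophile can add nowhere else. The forward reaction is a Thiele–Winter acetoxylation to triacetate 15, followed by deacetylation to triol 16 and re-oxidation.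

14 is traced back to 3-ethoxy-2-methyl-5-pentadecylphenol 13 by removing the C1 oxygen. In 13, C1 is the free position para to the phenolic carbon C4, the standard retron for a radical phenol-to-para-quinone oxidation. The gain is that a four-oxygen ring becomes a resorcinol monoether with only two oxygens, at C2 and C4, flanking the methyl carbon C3.

The benzene ring of 13 is cut at C3–C4 and C1–C2. This gives a two-carbon piece (C2 with ethoxy, C3 with methyl), 1-ethoxyprop-1-yne 8, and a four-carbon piece (C4 carbonyl, C5, C6 with the chain, C1), the vinylketene 9, whose storable form is 3-pentadecylcyclobut-2-en-1-one 5. The cut is made here because it pairs the nucleophilic carbon C3 (β to the ether oxygen) with the electrophilic ketene carbon C4, so the polarity of both partners dictates the orientation: methyl between the oxygens, chain meta to both. Other cuts would place the methyl or the chain on a partner with no electronic bias. The forward reaction must run four pericyclic events in one flask, through 9, the alkenylcyclobutenone 10, the dienylketene 11 and the dienone 12.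

Cyclobutenone 5 is traced back through its 4,4-dichloro derivative 4 to heptadec-1-yne 1 and dichloroketene 3, the latter generated from trichloroacetyl chloride 2. The bonds cut are C4–C1 and C5–C6 of the four-membered ring, a ketene–alkyne [2+2] cycloaddition. The electrophilic ketene carbon bonds to the terminal alkyne carbon, which places the chain on C6. The two chlorines that make the ketene reactive enough are removed reductively afterwards.

Ynol ether 8 is traced back to ethoxyacetylene 6 by cutting the C3–CH3 bond. The forward reaction is deprotonation to the acetylide 7 and C-methylation.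

**Alternatives that were turned down**

Alternative 1: Three-component carbene benzannulation.
- Disconnection: the ring is cut at C4–C5, C6–C1 and C1–C2. Heptadec-1-yne 1 supplies C5 and C6, a carbonyl ligand supplies C1, and the carbene carbon with its isopropenyl group supplies C4, C3 and C2.
- Forward key step: pentacarbonyl[methoxy(prop-1-en-2-yl)methylidene]chromium A1, a Fischer carbene complex of zerovalent chromium, is heated with 1. Alkyne insertion, CO insertion and electrocyclisation (Dötz benzannulation) should give 4-methoxy-5-methyl-2-pentadecylphenol A2, with the chain next to the new phenol carbon.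
- For: it is convergent, uses the purchased alkyne directly, and the regiochemistry with terminal alkynes is dependable. A2 is a hydroquinone monoether that one oxidative demethylation turns into 2-methyl-5-pentadecyl-1,4-benzoquinone A3.
- Against: A1 needs two steps to prepare and is used stoichiometrically, so a full equivalent of a toxic, air-sensitive metal carbonyl species is carried and must be decomplexed oxidatively. A3 has only the C1 and C4 oxygens, so C2 and C5 still have to be hydroxylated.
- Comparison: both ring-forming steps deliver two of the four oxygens. This alternative is probably a step or two shorter, since a 2,5-dialkylquinone can take up both missing heteroatoms in one double addition. The chosen strategy offers instead a metal-free, fully atom-economical key step from two small organic partners, with no chromium waste.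

Alternative 2: Squaric ester ring expansion.
- Disconnection: only C1–C2 is cut in the ring-forming step. C4, C5, C6 and C1 are the four ring carbons of a cyclobutenone and C3 and C2 a methoxypropenyl side chain.
- Forward key step: diisopropyl squarate A4 would take up a C15 alkyl nucleophile and, after acid work-up, a (Z)-β-methoxyalkenyl nucleophile at the carbonyl outside the vinylogous ester. This gives racemic 4-hydroxy-4-[(1Z)-1-methoxyprop-1-en-2-yl]-2-pentadecyl-3-(propan-2-yloxy)cyclobut-2-en-1-one A5. Heating A5 in toluene or xylene should open the ring (4π), close C1–C2 by 6π electrocyclisation and give 2-methoxy-3-methyl-6-pentadecyl-5-(propan-2-yloxy)benzene-1,4-diol A6 after tautomerisation.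
- For: every substituent is placed before the ring forms and all four oxygens are present, so no C–H oxidation is needed. A6 is two steps from the target (oxidation, double vinylogous ester hydrolysis), against four after the key step of the chosen route; on this point the alternative is clearly stronger.
- Against: the burden moves to the precursor. Two successive cryogenic organometallic additions are needed. The second uses a β-alkoxyalkenyl metal species that must be geometrically pure, is stable only cold and collapses by β-elimination on warming. Its halide precursor must also be made, and the long-chain organometallic adds a further preparation.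
- Comparison: overall length is similar. The chosen strategy reaches its precursors in three robust steps, so the uncertainty sits in the pericyclic step itself and not in reaching it.

Alternative 3: Biomimetic polyketide aldol.
- Disconnection: the ring bond C1–C6 is cut, unravelling the ring into the linear 4-methyl-3,5,7-trioxodocosanoic acid A7 (racemic).
- Forward key step: in buffered water the C2 methylene of A7 should add to its C7 ketone; dehydration and enolisation give 2,4-dihydroxy-3-methyl-6-pentadecylbenzoic acid A8.
- For: it mirrors the biosynthesis, the regiochemistry is written into the chain, the building blocks are cheap and no O-alkyl group has to be removed at the end; on reagent cost and on that last point it is stronger.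
- Against: A7 is a β,δ,ζ-triketo acid with a branch between two carbonyls. Its assembly needs polyanion acylations, and outside an enzyme nothing controls its folding. Lactonisation to a hydroxypyrone, Claisen-type closure and decarboxylation are as easy as the wanted aldol. After ring formation a decarboxylation to 2-methyl-5-pentadecylbenzene-1,3-diol A9 is needed, followed by the same two ring oxidations as in the chosen route, so no step is saved.
- Comparison: both routes reach the same resorcinol oxidation level. The chosen one does it in a single predictable cascade from two stable precursors and delivers a monoether, which keeps the later phenol oxidation site-specific.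

Key step: step 4

Remark: heptadec-1-yne and ethoxyacetylene (as its solution in hexanes) are treated as purchasable, and the target is written as one of its two equivalent dihydroxyquinone tautomers.

**Route**

Step 1
Reactants: 1 heptadec-1-yne; 2 trichloroacetyl chloride
Product: 4 4,4-dichloro-3-pentadecylcyclobut-2-en-1-one, via dichloroketene 3 (not isolated)
Conditions: Zn(Cu), Et2O/DME, slow addition of 2, 20 → 35 °C
Reagents that add atoms: none
Why: Zinc reduces 2 to dichloroketene 3, whose electrophilic carbonyl carbon bonds to the terminal carbon of 1 in a ketene–alkyne [2+2] cycloaddition, so the chain ends on C3 of the cyclobutenone; this is the standard entry to 3-alkyl-4,4-dichlorocyclobutenones.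

Step 2
Reactants: 4 4,4-dichloro-3-pentadecylcyclobut-2-en-1-one
Product: 5 3-pentadecylcyclobut-2-en-1-one
Conditions: Zn dust, AcOH, TMEDA, EtOH, 0 → 20 °C
Reagents that add atoms: none
Why: Zinc in buffered acetic acid removes both α-chlorines by successive reductive dehalogenation through zinc enolates; the amine buffer suppresses acid-promoted ring opening and over-reduction of the strained enone.

Step 3
Reactants: 6 ethoxyacetylene
Product: 8 1-ethoxyprop-1-yne, via lithium ethoxyacetylide 7 (not isolated)
Conditions: n-BuLi, THF, −78 °C; MeI, DMPU, −78 → 20 °C; aq. NaHCO3; fractional distillation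
Reagents that add atoms: iodomethane, CI
Why: The acetylenic proton of 6 is removed cleanly by n-BuLi and the acetylide 7 is C-methylated in the presence of the dipolar cosolvent (acetylide alkylation); the ynol ether tolerates base and is kept away from acid on work-up.

Step 4
Reactants: 5 3-pentadecylcyclobut-2-en-1-one; 8 1-ethoxyprop-1-yne
Product: 13 3-ethoxy-2-methyl-5-pentadecylphenol, via vinylketene 9 (not isolated), via alkenylcyclobutenone 10 (not isolated), via dienylketene 11 (not isolated), via cyclohexadienone 12 (not isolated)
Conditions: PhMe, sealed tube, 80 °C then 110 °C; then KOH, MeOH, 20 °C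
Reagents that add atoms: none
Why: At about 80 °C cyclobutenone 5 opens reversibly by conrotatory 4π electrocyclic ring opening to vinylketene 9, which is captured in a [2+2] cycloaddition by the electron-rich triple bond of 8. The ynol ether is polarised so that its methyl-bearing carbon is the nucleophile; it bonds to the ketene carbonyl carbon (C3–C4) while the ethoxy-bearing carbon bonds to the ketene α-carbon (C1–C2), giving 10. Cyclobutenone 10 opens in a second 4π step to dienylketene 11, and the six-membered ring closes by thermal disrotatory 6π electrocyclisation between the ketene carbon C4 and the methylidene carbon C5, re-forming the bond broken in the first opening; enolisation of dienone 12 gives the phenol. The closest known reaction type is the Danheiser benzannulation of 3-alkylcyclobutenones with alkoxy- and siloxyalkynes to resorcinol monoethers. No stereocenter survives: the sp3 centre of 10 and the double-bond geometry of 11 are lost on aromatisation, and the reversible opening of 10 funnels material through the isomer of 11 that can cyclise. The one selectivity needed is the orientation of the [2+2], and the donor oxygen of 8 secures it, placing the methyl between the two oxygens and the chain meta to both. Holding at 80 °C until 8 is consumed keeps the ethyl ynol ether below its retro-ene fragmentation temperature, and the KOH/MeOH treatment returns any phenol that a ketene has acylated.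

Step 5
Reactants: 13 3-ethoxy-2-methyl-5-pentadecylphenol
Product: 14 2-ethoxy-3-methyl-6-pentadecyl-1,4-benzoquinone
Conditions: (KSO3)2NO, KH2PO4, Bu4NHSO4 (cat.), CH2Cl2/H2O, 20 °C
Reagents that add atoms: potassium nitrosodisulfonate (KSO3)2NO, [K+].[K+].[O]N(S(=O)(=O)[O-])S(=O)(=O)[O-]
Why: Teuber oxidation: one equivalent of the nitroxyl radical abstracts the phenolic hydrogen, a second adds to the phenoxyl radical at the free para carbon C1, and loss of imidodisulfonate gives the para-quinone. The same oxidation is standard for 3-alkoxy-5-alkylphenols, and the phase-transfer salt brings the oxidant to the lipophilic substrate.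

Step 6
Reactants: 14 2-ethoxy-3-methyl-6-pentadecyl-1,4-benzoquinone
Product: 15 5-ethoxy-6-methyl-3-pentadecylbenzene-1,2,4-triyl triacetate
Conditions: Ac2O, H2SO4 (cat.), 20 → 40 °C
Reagents that add atoms: acetic anhydride, CC(=O)OC(C)=O
Why: Thiele–Winter acetoxylation: the acid-activated quinone takes up acetate in a conjugate sense at its only unsubstituted carbon C5, which is β to the C1 carbonyl (the C4 carbonyl is deactivated as a vinylogous ester). The resulting hydroquinone is acetylated in situ, so the hydroxyquinone oxidation level is stored as a stable triacetate.

Step 7
Reactants: 15 5-ethoxy-6-methyl-3-pentadecylbenzene-1,2,4-triyl triacetate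
Product: 17 2-ethoxy-5-hydroxy-3-methyl-6-pentadecyl-1,4-benzoquinone, via benzenetriol 16 (not isolated)
Conditions: HCl, EtOH, reflux, N2; then FeCl3, H2O/EtOH, 20 °C
Reagents that add atoms: none
Why: Acid-catalysed transesterification in ethanol removes the three acetyl groups without touching the aryl ethyl ether (ethanol makes any alkoxy exchange degenerate), and FeCl3 oxidises the electron-rich triol 16 to the para-quinone tautomer of the hydroxyquinone.

Step 8
Reactants: 17 2-ethoxy-5-hydroxy-3-methyl-6-pentadecyl-1,4-benzoquinone
Product: 18 2,5-dihydroxy-3-methyl-6-pentadecyl-1,4-benzoquinone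
Conditions: NaOH (2 M aq.), EtOH, 70 °C, N2; then HCl (aq.)
Reagents that add atoms: sodium hydroxide, [Na+].[OH-]
Why: The C2 ethoxy group is the alkoxy end of a vinylogous ester (O–C2=C3–C4=O), so hydroxide adds at C2 and expels ethoxide (addition–elimination), as in the alkaline hydrolysis of 2,5-dialkoxyquinones to 2,5-dihydroxyquinones. The doubly deprotonated dihydroxyquinone is the thermodynamic sink, and acidification releases 18.

**Compound list**

1 | heptadec-1-yne | CCCCCCCCCCCCCCCC#C | starting material
2 | trichloroacetyl chloride | ClC(=O)C(Cl)(Cl)Cl | starting material
3 | dichloroketene (2,2-dichloroethen-1-one) | ClC(Cl)=C=O | intermediate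
4 | 4,4-dichloro-3-pentadecylcyclobut-2-en-1-one | CCCCCCCCCCCCCCCC1=CC(=O)C1(Cl)Cl | intermediate
5 | 3-pentadecylcyclobut-2-en-1-one | CCCCCCCCCCCCCCCC1=CC(=O)C1 | intermediate
6 | ethoxyacetylene (ethoxyethyne) | CCOC#C | starting material
7 | lithium ethoxyacetylide | [Li]C#COCC | intermediate
8 | 1-ethoxyprop-1-yne | CC#COCC | intermediate
9 | 3-methylideneoctadec-1-en-1-one (vinylketene) | CCCCCCCCCCCCCCCC(=C)C=C=O | intermediate
10 | 3-ethoxy-4-(heptadec-1-en-2-yl)-2-methylcyclobut-2-en-1-one (racemic) | CCCCCCCCCCCCCCCC(=C)C1C(OCC)=C(C)C1=O | intermediate
11 | (3E)-3-ethoxy-2-methyl-5-methylideneicosa-1,3-dien-1-one (dienylketene) | CCCCCCCCCCCCCCCC(=C)/C=C(OCC)\C(C)=C=O | intermediate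
12 | 3-ethoxy-2-methyl-5-pentadecylcyclohexa-2,4-dien-1-one | CCCCCCCCCCCCCCCC1=CC(OCC)=C(C)C(=O)C1 | intermediate
13 | 3-ethoxy-2-methyl-5-pentadecylphenol | CCCCCCCCCCCCCCCc1cc(O)c(C)c(OCC)c1 | intermediate
14 | 2-ethoxy-3-methyl-6-pentadecylcyclohexa-2,5-diene-1,4-dione | CCCCCCCCCCCCCCCC1=CC(=O)C(C)=C(OCC)C1=O | intermediate
15 | 5-ethoxy-6-methyl-3-pentadecylbenzene-1,2,4-triyl triacetate | CCCCCCCCCCCCCCCc1c(OC(C)=O)c(OC(C)=O)c(C)c(OCC)c1OC(C)=O | intermediate
16 | 5-ethoxy-6-methyl-3-pentadecylbenzene-1,2,4-triol | CCCCCCCCCCCCCCCc1c(O)c(O)c(C)c(OCC)c1O | intermediate
17 | 2-ethoxy-5-hydroxy-3-methyl-6-pentadecylcyclohexa-2,5-diene-1,4-dione | CCCCCCCCCCCCCCCC1=C(O)C(=O)C(C)=C(OCC)C1=O | intermediate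
18 | 2,5-dihydroxy-3-methyl-6-pentadecylcyclohexa-2,5-diene-1,4-dione | CCCCCCCCCCCCCCCC1=C(O)C(=O)C(C)=C(O)C1=O | target

**Step count and risks**

Total step count: 8. Longest linear sequence: 7 steps (steps 1, 2, 4, 5, 6, 7, 8 from heptadec-1-yne 1); step 3 is a one-step branch.

Step 4 (key step). The most likely failures are loss of the vinylketene by O-acylation of phenol already formed, and retro-ene fragmentation of the ethyl ynol ether (loss of ethylene) before the second ring opening is complete. The two ring openings need different temperatures, and the ynol ether is volatile and heat-sensitive. The fallback changes the ketenophile class and the protecting-group logic; it sets out from cyclobutenone 5 and comes back at phenol 13. Propynyllithium would be oxidised with LiOOt-Bu to lithium prop-1-yn-1-olate F1 and O-silylated with TIPSOTf to triisopropyl(prop-1-yn-1-yloxy)silane F2, which is involatile and not prone to the retro-ene pathway. Heated with 5 in toluene, it should give 2-methyl-5-pentadecyl-3-[tri(propan-2-yl)silyloxy]phenol F3 by the same cascade. The 2-methyl-5-pentadecylresorcinol core is symmetric about the C3–C6 axis, so it does not matter which oxygen carries the ethyl group. Mitsunobu ethylation of the free hydroxyl (EtOH, PPh3, DIAD) would give (3-ethoxy-2-methyl-5-pentadecylphenoxy)tri(propan-2-yl)silane F4, and desilylation with Bu4NF would give 13.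

Step 6. The most likely failure is sluggish conjugate addition of acetate, because the quinone is trisubstituted and carries a donor group, with acid-induced loss or exchange of the ethoxy group and decomposition on forcing. The fallback replaces acid-mediated oxygen addition by amine addition; it sets out from quinone 14 and comes back at the target 18, replacing steps 6 to 8. Methylamine in ethanol under oxygen should add at C5 with re-oxidation by air and displace ethoxide at C2 by addition–elimination, giving 3-methyl-2,5-bis(methylamino)-6-pentadecylcyclohexa-2,5-diene-1,4-dione F5. Hot aqueous H2SO4 in acetic acid would hydrolyse both vinylogous amides to 18.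

Step 5. The most likely failure is incomplete oxidation with oxidative coupling of phenoxyl radicals, because the C15 chain keeps the phenol out of the aqueous phase that holds the oxidant; attack of the second radical at the ortho carbon C5 instead of C1 would divert material to an ortho-quinone. The fallback fixes the para position by an ionic reaction; it sets out from phenol 13 and comes back at quinone 14. Nitrosation (NaNO2, AcOH/EtOH, 0 °C) is strongly para-selective for phenols and should give 3-ethoxy-2-methyl-4-nitroso-5-pentadecylphenol F6. Reduction with Na2S2O4 in aqueous ethanol would give 4-amino-3-ethoxy-2-methyl-5-pentadecylphenol F7, and oxidation with FeCl3 in dilute HCl would give 14 by hydrolysis of the quinone imine.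

Step 3. The most likely failure is slow C-alkylation of the oxygen-stabilised acetylide together with loss of the volatile, acid-sensitive product on separation from solvents of similar boiling point. The fallback does without 8 and introduces the methyl group on the arene; it sets out from ethoxyacetylene 6 and cyclobutenone 5 and comes back at phenol 13. Heating 5 with 6 under the conditions of step 4 should give 3-ethoxy-5-pentadecylphenol F8 by the same cascade. Protection with MOMCl and i-Pr2NEt would give 1-ethoxy-3-(methoxymethoxy)-5-pentadecylbenzene F9. Lithiation between the two oxygens with n-BuLi in THF and quenching with MeI would give 1-ethoxy-3-(methoxymethoxy)-2-methyl-5-pentadecylbenzene F10. HCl in methanol would remove the acetal to give 13.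

**Further compounds**

F1 | step 4 | lithium prop-1-yn-1-olate | [Li+].CC#C[O-]
F2 | step 4 | triisopropyl(prop-1-yn-1-yloxy)silane | CC#CO[Si](C(C)C)(C(C)C)C(C)C
F3 | step 4 | 2-methyl-5-pentadecyl-3-[tri(propan-2-yl)silyloxy]phenol | CCCCCCCCCCCCCCCc1cc(O)c(C)c(O[Si](C(C)C)(C(C)C)C(C)C)c1
F4 | step 4 | (3-ethoxy-2-methyl-5-pentadecylphenoxy)tri(propan-2-yl)silane | CCCCCCCCCCCCCCCc1cc(OCC)c(C)c(O[Si](C(C)C)(C(C)C)C(C)C)c1
F5 | step 6 | 3-methyl-2,5-bis(methylamino)-6-pentadecylcyclohexa-2,5-diene-1,4-dione | CCCCCCCCCCCCCCCC1=C(NC)C(=O)C(C)=C(NC)C1=O
F6 | step 5 | 3-ethoxy-2-methyl-4-nitroso-5-pentadecylphenol | CCCCCCCCCCCCCCCc1cc(O)c(C)c(OCC)c1N=O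
F7 | step 5 | 4-amino-3-ethoxy-2-methyl-5-pentadecylphenol | CCCCCCCCCCCCCCCc1cc(O)c(C)c(OCC)c1N
F8 | step 3 | 3-ethoxy-5-pentadecylphenol | CCCCCCCCCCCCCCCc1cc(O)cc(OCC)c1
F9 | step 3 | 1-ethoxy-3-(methoxymethoxy)-5-pentadecylbenzene | CCCCCCCCCCCCCCCc1cc(OCC)cc(OCOC)c1
F10 | step 3 | 1-ethoxy-3-(methoxymethoxy)-2-methyl-5-pentadecylbenzene | CCCCCCCCCCCCCCCc1cc(OCC)c(C)c(OCOC)c1
A1 | alternative 1 | pentacarbonyl[methoxy(prop-1-en-2-yl)methylidene]chromium | COC(C(C)=C)=[Cr](=C=O)(=C=O)(=C=O)(=C=O)=C=O
A2 | alternative 1 | 4-methoxy-5-methyl-2-pentadecylphenol | CCCCCCCCCCCCCCCc1cc(OC)c(C)cc1O
A3 | alternative 1 | 2-methyl-5-pentadecylcyclohexa-2,5-diene-1,4-dione | CCCCCCCCCCCCCCCC1=CC(=O)C(C)=CC1=O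
A4 | alternative 2 | diisopropyl squarate (3,4-di(propan-2-yloxy)cyclobut-3-ene-1,2-dione) | CC(C)OC1=C(OC(C)C)C(=O)C1=O
A5 | alternative 2 | 4-hydroxy-4-[(1Z)-1-methoxyprop-1-en-2-yl]-2-pentadecyl-3-(propan-2-yloxy)cyclobut-2-en-1-one (racemic) | CCCCCCCCCCCCCCCC1=C(OC(C)C)C(O)(/C(C)=C\OC)C1=O
A6 | alternative 2 | 2-methoxy-3-methyl-6-pentadecyl-5-(propan-2-yloxy)benzene-1,4-diol | CCCCCCCCCCCCCCCc1c(O)c(OC)c(C)c(O)c1OC(C)C
A7 | alternative 3 | 4-methyl-3,5,7-trioxodocosanoic acid (racemic) | CCCCCCCCCCCCCCCC(=O)CC(=O)C(C)C(=O)CC(=O)O
A8 | alternative 3 | 2,4-dihydroxy-3-methyl-6-pentadecylbenzoic acid | CCCCCCCCCCCCCCCc1cc(O)c(C)c(O)c1C(=O)O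
A9 | alternative 3 | 2-methyl-5-pentadecylbenzene-1,3-diol | CCCCCCCCCCCCCCCc1cc(O)c(C)c(O)c1
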